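Late in this flask, electrophile and the last free nucleophile meet one for one, so I reckon backwards from the end.

electrophile 0.68 M; solid base 0.340 M; time 4.0 min

1. the concentration of nucleophile at which the part of the electrophile that has reacted at 4.0 min is just 95%, in M

    acid set free → by-product carried off (k1 = 0.14 s⁻¹)
    solid base ⇌ free base, rate k2*(cs2 - [free base]) while solid is left; crystals form when [free base] > cs2 (cs2 = 0.65 M, k2 = 0.21 s⁻¹)
    nucleophile + acid set free ⇌ protonated nucleophile, settled at all times (K3 = 32 M⁻¹)
    acid set free + free base ⇌ salt of the base, settled at all times (K4 = 27000 M⁻¹)
    electrophile + nucleophile → acid set free + target (k5 = 1.6 M⁻¹ s⁻¹)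

My first answer is the stoichiometric floor: reaching 95.0% consumes 0.646 M of nucleophile and leaves 0.0340 M of electrophile. Charged at that floor, the nucleophile is the limiting reagent, and its decay at late times is pseudo-first-order in the electrophile left over. I call 18.4 s the tail time, one over the coupling constant times that leftover electrophile.

The half-life of free acid by step 1 alone, 4.95 s, says nothing of acid held as protonated nucleophile or salt of the base, so I do not hold it against the tail time. It and the dissolving time of 4.76 s are far shorter than the run, and on that ground I set them aside. That leaves two times, the tail time and the run of 4.0 min, which is longer by a factor of 13.1.

Now I put the floor back in and go round once more. With the tail counted over the whole run, the free nucleophile at the end comes to about 7.27 × 10⁻⁸ M; with the tail counted over the second half of the run, to allow for bound acid, it comes to about 4.97 × 10⁻⁵ M. Even the larger estimate is far smaller than the floor, so my second round stays at 0.646 M.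

The forecast gives 0.6461 M, with a range of 0.646 M to 0.652 M, and says “the answer sits just above the stoichiometric floor”. My figure is close to the forecast's, at the low end of that range.

The simulation gives 0.646 M. Half of the carrying-off of acid up to 4.0 min is done by 0.347 min, a longer time than the tail time. Electrophile used already stands at 95.0% at 2.00 min. Free nucleophile falls from 2.86% of its charge at 0.400 min to 0.0426% at 2.00 min, which reads as 22.8 s per e-fold, against the tail time of 18.4 s.

All constants are made up, and the outcome is calculated.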